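Ring positions follow elemane numbering: the cyclohexane is C5–C10, with quaternary C10 (methyl, vinyl), ring methylene C9, angelate carbon C8 and lactone carbons C7 and C6. The key step exploits the C8–C9–C10 segment: C9, the only unsubstituted ring carbon, lies between oxygenated C8 and methyl-bearing C10. A cyclopentene silyl enol ether C8(OSi)=C10(CH3), made by cuprate addition to a purchased (S)-4-silyloxycyclopentenone, is cyclopropanated, and FeCl3 then cuts the shared C8–C10 bond (Ito–Saegusa enlargement), turning the five-membered ring into the six-membered β-methyl enone in one operation. Its C5 substituent steers vinyl cuprate to C10; C7 and C8 follow by substrate control from the single purchased stereocentre at C6.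

Key step: step 5

Remark: (S)-4-(tert-butyldimethylsilyloxy)cyclopent-2-en-1-one and angelic acid are taken as commercial; C-numbers in the text are elemane positions of the target.

Step 1
Reactants: 1 (S)-4-[(tert-butyldimethylsilyl)oxy]cyclopent-2-en-1-one
Product: 2 (S)-4-[(tert-butyldimethylsilyl)oxy]-2-iodocyclopent-2-en-1-one
Conditions: I2, pyridine, CH2Cl2, 0 °C to rt
Reagents that add atoms: iodine II
Why: Pyridine-mediated α-iodination of an enone (conjugate addition of pyridine, iodination of the enolate, elimination) touches only the α-carbon and leaves the silyloxy stereocentre intact.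

Step 2
Reactants: 2 (S)-4-[(tert-butyldimethylsilyl)oxy]-2-iodocyclopent-2-en-1-one
Product: 3 (S)-4-[(tert-butyldimethylsilyl)oxy]-2-methylcyclopent-2-en-1-one
Conditions: Me4Sn, Pd2(dba)3 (cat.), AsPh3, CuI, NMP, 60 °C
Reagents that add atoms: tetramethylstannane C[Sn](C)(C)C
Why: Stille cross-coupling of the α-iodo enone proceeds under neutral conditions, which avoids base-induced loss of the β-silyloxy group.

Step 3
Reactants: 3 (S)-4-[(tert-butyldimethylsilyl)oxy]-2-methylcyclopent-2-en-1-one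
Product: 4 {[(3S,4S)-4-[(tert-butyldimethylsilyl)oxy]-2-methyl-3-(prop-1-en-2-yl)cyclopent-1-en-1-yl]oxy}trimethylsilane
Conditions: CH2=C(CH3)MgBr, CuBr·SMe2 (cat.), TMSCl, DMPU, THF, −78 °C; Et3N, pentane work-up
Reagents that add atoms: isopropenylmagnesium bromide C=C(C)[Mg]Br; chlorotrimethylsilane C[Si](C)(C)Cl
Why: Copper-catalysed conjugate addition should occur anti to the C6 silyloxy group (as in prostaglandin-type 1,4-additions) and so set C5, while TMSCl traps the enolate regiospecifically as the C8=C10 silyl enol ether.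

Step 4
Reactants: 4 {[(3S,4S)-4-[(tert-butyldimethylsilyl)oxy]-2-methyl-3-(prop-1-en-2-yl)cyclopent-1-en-1-yl]oxy}trimethylsilane
Product: 5 tert-butyl{[(1S,2S,3S,5S)-1-methyl-2-(prop-1-en-2-yl)-5-[(trimethylsilyl)oxy]bicyclo[3.1.0]hexan-3-yl]oxy}dimethylsilane (cyclopropane CH2 on the face opposite to the isopropenyl group)
Conditions: Et2Zn, CH2I2, CH2Cl2, 0 °C
Reagents that add atoms: diiodomethane ICI
Why: In this Furukawa–Simmons–Smith cyclopropanation the electrophilic zinc carbenoid should attack the electron-rich silyl enol ether faster than the isopropenyl group and on the face anti to it, and the two new stereocentres (C8, C10) are erased in step 5.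

Step 5
Reactants: 5 tert-butyl{[(1S,2S,3S,5S)-1-methyl-2-(prop-1-en-2-yl)-5-[(trimethylsilyl)oxy]bicyclo[3.1.0]hexan-3-yl]oxy}dimethylsilane
Product: 7 (4S,5S)-5-[(tert-butyldimethylsilyl)oxy]-3-methyl-4-(prop-1-en-2-yl)cyclohex-2-en-1-one, via chloro ketone 6 (not isolated)
Conditions: FeCl3 (2.2 equiv), DMF, 0 °C; then NaOAc, MeOH, 40 °C
Reagents that add atoms: none
Why: Trivalent iron exchanges the trimethylsilyl group to give an iron cyclopropoxide, whose homolysis to the alkoxy radical is followed by β-scission of the shared C8–C10 bond; the tertiary β-keto radical at C10 takes chlorine from FeCl3 to give chloro ketone 6, and acetate then removes HCl across C9–C10. The closest known reaction is the Ito–Saegusa FeCl3 ring enlargement of 1-siloxybicyclo[n.1.0]alkanes to 2-cycloalkenones. No new ring is closed: the five-membered ring C5–C6–C7–C8–C10 grows to the six-membered ring by opening of the fused cyclopropane, which places the carbenoid carbon C9 between C8 and C10. No stereocentre is created, and C5 and C6 are remote from the bonds that change and are carried through. The step needs cleavage of the internal and not an external cyclopropane bond, which the methyl group at C10 secures because only that cleavage gives a tertiary radical in an unstrained ring, and it needs elimination toward C9, which the acidity of the C9 hydrogens next to the ketone secures. The isopropenyl group and the silyl ether should not be attacked by FeCl3 in DMF at 0 °C.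

Step 6
Reactants: 7 (4S,5S)-5-[(tert-butyldimethylsilyl)oxy]-3-methyl-4-(prop-1-en-2-yl)cyclohex-2-en-1-one
Product: 9 (3S,4S,5S)-5-[(tert-butyldimethylsilyl)oxy]-3-ethenyl-3-methyl-4-(prop-1-en-2-yl)cyclohexan-1-one, via trimethylsilyl enol ether 8 (not isolated)
Conditions: CH2=CHMgBr, CuBr·SMe2, TMSCl, THF, −78 to −40 °C; then AcOH, H2O, THF, rt
Reagents that add atoms: vinylmagnesium bromide C=C[Mg]Br
Why: In this TMSCl-accelerated copper-mediated conjugate addition the vinyl group should enter C10 anti to the adjacent C5 isopropenyl group (axial attack on the half-chair with C5 pseudoaxial, as with γ-substituted cyclohexenones), which sets the quaternary centre, and the enol ether 8 is hydrolysed on work-up.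

Step 7
Reactants: 9 (3S,4S,5S)-5-[(tert-butyldimethylsilyl)oxy]-3-ethenyl-3-methyl-4-(prop-1-en-2-yl)cyclohexan-1-one
Product: 10 methyl 2-[(1S,2R,3S,4S)-2-[(tert-butyldimethylsilyl)oxy]-4-ethenyl-4-methyl-6-oxo-3-(prop-1-en-2-yl)cyclohexyl]acetate
Conditions: LiN(i-Pr)2, THF, −78 °C; BrCH2CO2Me, DMPU, −78 to −30 °C; then DBU (cat.), CH2Cl2, rt
Reagents that add atoms: methyl bromoacetate COC(=O)CBr
Why: Kinetic deprotonation should occur at C7, away from the neopentyl C9, and enolate alkylation followed by base equilibration of the epimerisable C7 should place the acetate arm equatorial and trans to the C6 silyloxy group (thermodynamic control).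

Step 8
Reactants: 10 methyl 2-[(1S,2R,3S,4S)-2-[(tert-butyldimethylsilyl)oxy]-4-ethenyl-4-methyl-6-oxo-3-(prop-1-en-2-yl)cyclohexyl]acetate
Product: 12 (3aS,6S,7S,7aR)-6-ethenyl-6-methyl-7-(prop-1-en-2-yl)hexahydro-1-benzofuran-2,4-dione (trans-fused), via hydroxy ester 11 (not isolated)
Conditions: HF·pyridine, THF, 0 °C to rt; then TsOH (cat.), benzene, rt
Reagents that add atoms: none
Why: Desilylation frees the C6 hydroxyl, which lies trans-diequatorial to the C7 acetate arm and should close the trans-fused γ-lactone by acid-catalysed lactonisation while the C8 ketone cannot compete.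

Step 9
Reactants: 12 (3aS,6S,7S,7aR)-6-ethenyl-6-methyl-7-(prop-1-en-2-yl)hexahydro-1-benzofuran-2,4-dione
Product: 13 (3aR,4R,6S,7S,7aR)-6-ethenyl-4-hydroxy-6-methyl-7-(prop-1-en-2-yl)hexahydro-1-benzofuran-2(3H)-one (axial 8β-alcohol)
Conditions: LiBH(s-Bu)3, THF, −78 °C; AcOH quench at −78 °C
Reagents that add atoms: none
Why: In this steric-approach-controlled ketone reduction the bulky hydride should attack C8 from the equatorial direction, because the axial C10 methyl group blocks the axial trajectory, giving the axial alcohol, and the lactone is not reduced at −78 °C.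

Step 10
Reactants: 13 (3aR,4R,6S,7S,7aR)-6-ethenyl-4-hydroxy-6-methyl-7-(prop-1-en-2-yl)hexahydro-1-benzofuran-2(3H)-one
Product: 16 (3aR,4R,6S,7S,7aR)-6-ethenyl-4-hydroxy-6-methyl-3-methylidene-7-(prop-1-en-2-yl)hexahydro-1-benzofuran-2(3H)-one, via Mannich base 14 (not isolated), via methiodide 15 (not isolated)
Conditions: LiN(i-Pr)2 (2.3 equiv), THF, −78 °C; CH2=NMe2+ I−, −78 °C to rt; aqueous work-up; MeI, MeOH, rt; NaHCO3 (aq), CH2Cl2
Reagents that add atoms: N,N-dimethylmethyleneiminium iodide C=[N+](C)C.[I-]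
Why: Eschenmoser methylenation (lactone enolate Mannich reaction, quaternisation, Hofmann-type elimination) installs the exocyclic methylene at C11, with the extra equivalent of base holding the C8 hydroxyl as its alkoxide.

Step 11
Reactants: 16 (3aR,4R,6S,7S,7aR)-6-ethenyl-4-hydroxy-6-methyl-3-methylidene-7-(prop-1-en-2-yl)hexahydro-1-benzofuran-2(3H)-one; 17 angelic acid [(2Z)-2-methylbut-2-enoic acid]
Product: 18 (3aR,4S,6S,7S,7aR)-6-ethenyl-6-methyl-3-methylidene-2-oxo-7-(prop-1-en-2-yl)octahydro-1-benzofuran-4-yl (2Z)-2-methylbut-2-enoate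
Conditions: PPh3, DIAD, toluene, 0 °C to rt
Reagents that add atoms: none
Why: Mitsunobu esterification should displace the activated axial C8 hydroxyl by angelate with inversion (SN2) to give the equatorial 8α-ester under neutral conditions that do not isomerise the Z-olefin.

Step 12
Reactants: 18 (3aR,4S,6S,7S,7aR)-6-ethenyl-6-methyl-3-methylidene-2-oxo-7-(prop-1-en-2-yl)octahydro-1-benzofuran-4-yl (2Z)-2-methylbut-2-enoate
Product: 19 (3aR,4S,6S,7R,7aR)-6-ethenyl-7-(3-hydroxyprop-1-en-2-yl)-6-methyl-3-methylidene-2-oxooctahydro-1-benzofuran-4-yl (2Z)-2-methylbut-2-enoate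
Conditions: SeO2 (0.5 equiv), t-BuOOH, CH2Cl2, rt
Reagents that add atoms: selenium dioxide O=[Se]=O; tert-butyl hydroperoxide CC(C)(C)OO
Why: SeO2 allylic oxidation (ene reaction then [2,3]-sigmatropic shift) should select the methyl group of the isopropenyl unit, the only electron-rich olefin with allylic hydrogens, since the vinyl group has none and the acrylate-type olefins are deactivated.

Step 13
Reactants: 19 (3aR,4S,6S,7R,7aR)-6-ethenyl-7-(3-hydroxyprop-1-en-2-yl)-6-methyl-3-methylidene-2-oxooctahydro-1-benzofuran-4-yl (2Z)-2-methylbut-2-enoate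
Product: 21 2-[(3aR,4S,6S,7R,7aR)-6-ethenyl-6-methyl-4-{[(2Z)-2-methylbut-2-enoyl]oxy}-3-methylidene-2-oxooctahydro-1-benzofuran-7-yl]prop-2-enoic acid (target), via enal 20 (not isolated)
Conditions: MnO2, CH2Cl2, rt; then NaClO2, NaH2PO4, 2-methyl-2-butene, t-BuOH/H2O, 0 °C
Reagents that add atoms: sodium chlorite [Na+].[O-]Cl=O
Why: MnO2 oxidises only the allylic alcohol to the enal, and Pinnick oxidation then gives the acrylic acid without touching the other olefins, the lactone or the angelate.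

Compound list
1 | (S)-4-[(tert-butyldimethylsilyl)oxy]cyclopent-2-en-1-one | O=C1C=C[C@@H](O[Si](C)(C)C(C)(C)C)C1 | starting material
2 | (S)-4-[(tert-butyldimethylsilyl)oxy]-2-iodocyclopent-2-en-1-one | O=C1C(I)=C[C@@H](O[Si](C)(C)C(C)(C)C)C1 | intermediate
3 | (S)-4-[(tert-butyldimethylsilyl)oxy]-2-methylcyclopent-2-en-1-one | CC1=C[C@@H](O[Si](C)(C)C(C)(C)C)CC1=O | intermediate
4 | {[(3S,4S)-4-[(tert-butyldimethylsilyl)oxy]-2-methyl-3-(prop-1-en-2-yl)cyclopent-1-en-1-yl]oxy}trimethylsilane (3,4-trans) | CC1=C(O[Si](C)(C)C)C[C@H](O[Si](C)(C)C(C)(C)C)[C@H]1C(C)=C | intermediate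
5 | tert-butyl{[(1S,2S,3S,5S)-1-methyl-2-(prop-1-en-2-yl)-5-[(trimethylsilyl)oxy]bicyclo[3.1.0]hexan-3-yl]oxy}dimethylsilane (cyclopropane anti to isopropenyl) | C[C@@]12C[C@]1(O[Si](C)(C)C)C[C@H](O[Si](C)(C)C(C)(C)C)[C@H]2C(C)=C | intermediate
6 | (4R,5S)-5-[(tert-butyldimethylsilyl)oxy]-3-chloro-3-methyl-4-(prop-1-en-2-yl)cyclohexan-1-one (C3 epimers) | CC1(Cl)CC(=O)C[C@H](O[Si](C)(C)C(C)(C)C)[C@H]1C(C)=C | intermediate
7 | (4S,5S)-5-[(tert-butyldimethylsilyl)oxy]-3-methyl-4-(prop-1-en-2-yl)cyclohex-2-en-1-one | CC1=CC(=O)C[C@H](O[Si](C)(C)C(C)(C)C)[C@H]1C(C)=C | intermediate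
8 | trimethylsilyl enol ether (C8=C9) of ketone 9 | C=C[C@]1(C)C=C(O[Si](C)(C)C)C[C@H](O[Si](C)(C)C(C)(C)C)[C@H]1C(C)=C | intermediate
9 | (3S,4S,5S)-5-[(tert-butyldimethylsilyl)oxy]-3-ethenyl-3-methyl-4-(prop-1-en-2-yl)cyclohexan-1-one | C=C[C@]1(C)CC(=O)C[C@H](O[Si](C)(C)C(C)(C)C)[C@H]1C(C)=C | intermediate
10 | methyl 2-[(1S,2R,3S,4S)-2-[(tert-butyldimethylsilyl)oxy]-4-ethenyl-4-methyl-6-oxo-3-(prop-1-en-2-yl)cyclohexyl]acetate | C=C[C@]1(C)CC(=O)[C@@H](CC(=O)OC)[C@H](O[Si](C)(C)C(C)(C)C)[C@H]1C(C)=C | intermediate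
11 | methyl 2-[(1S,2R,3S,4S)-4-ethenyl-2-hydroxy-4-methyl-6-oxo-3-(prop-1-en-2-yl)cyclohexyl]acetate | C=C[C@]1(C)CC(=O)[C@@H](CC(=O)OC)[C@H](O)[C@H]1C(C)=C | intermediate
12 | (3aS,6S,7S,7aR)-6-ethenyl-6-methyl-7-(prop-1-en-2-yl)hexahydro-1-benzofuran-2,4-dione | C=C[C@]1(C)CC(=O)[C@H]2CC(=O)O[C@@H]2[C@H]1C(C)=C | intermediate
13 | (3aR,4R,6S,7S,7aR)-6-ethenyl-4-hydroxy-6-methyl-7-(prop-1-en-2-yl)hexahydro-1-benzofuran-2(3H)-one | C=C[C@]1(C)C[C@@H](O)[C@H]2CC(=O)O[C@@H]2[C@H]1C(C)=C | intermediate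
14 | 3-[(dimethylamino)methyl] derivative of 13 (C3 epimers) | C=C[C@]1(C)C[C@@H](O)[C@H]2C(CN(C)C)C(=O)O[C@@H]2[C@H]1C(C)=C | intermediate
15 | trimethylammonium iodide (methiodide) of 14 | C=C[C@]1(C)C[C@@H](O)[C@H]2C(C[N+](C)(C)C)C(=O)O[C@@H]2[C@H]1C(C)=C.[I-] | intermediate
16 | (3aR,4R,6S,7S,7aR)-6-ethenyl-4-hydroxy-6-methyl-3-methylidene-7-(prop-1-en-2-yl)hexahydro-1-benzofuran-2(3H)-one | C=C[C@]1(C)C[C@@H](O)[C@H]2C(=C)C(=O)O[C@@H]2[C@H]1C(C)=C | intermediate
17 | angelic acid, (2Z)-2-methylbut-2-enoic acid | C/C=C(/C)C(=O)O | starting material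
18 | (3aR,4S,6S,7S,7aR)-6-ethenyl-6-methyl-3-methylidene-2-oxo-7-(prop-1-en-2-yl)octahydro-1-benzofuran-4-yl (2Z)-2-methylbut-2-enoate | C=C[C@]1(C)C[C@H](OC(=O)/C(C)=C\C)[C@H]2C(=C)C(=O)O[C@@H]2[C@H]1C(C)=C | intermediate
19 | (3aR,4S,6S,7R,7aR)-6-ethenyl-7-(3-hydroxyprop-1-en-2-yl)-6-methyl-3-methylidene-2-oxooctahydro-1-benzofuran-4-yl (2Z)-2-methylbut-2-enoate | C=C[C@]1(C)C[C@H](OC(=O)/C(C)=C\C)[C@H]2C(=C)C(=O)O[C@@H]2[C@H]1C(=C)CO | intermediate
20 | (3aR,4S,6S,7R,7aR)-6-ethenyl-6-methyl-3-methylidene-2-oxo-7-(3-oxoprop-1-en-2-yl)octahydro-1-benzofuran-4-yl (2Z)-2-methylbut-2-enoate | C=C[C@]1(C)C[C@H](OC(=O)/C(C)=C\C)[C@H]2C(=C)C(=O)O[C@@H]2[C@H]1C(=C)C=O | intermediate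
21 | 2-[(3aR,4S,6S,7R,7aR)-6-ethenyl-6-methyl-4-{[(2Z)-2-methylbut-2-enoyl]oxy}-3-methylidene-2-oxooctahydro-1-benzofuran-7-yl]prop-2-enoic acid | C=C[C@]1(C)C[C@H](OC(=O)/C(C)=C\C)[C@H]2C(=C)C(=O)O[C@@H]2[C@H]1C(=C)C(=O)O | target

Total step count: 13
Longest linear sequence: 13 steps (from 1 to 21)

Steps most likely to fail

Step 5. What may go wrong: FeCl3 may strip the tert-butyldimethylsilyl ether, and the β-silyloxy chloro ketone may lose silanol during dehydrochlorination and aromatise. Fallback: it sets out from 4 and keeps the one-carbon enlargement of the five-membered ring, but through a different mechanism. Dibromocarbene (CHBr3, KOt-Bu, pentane, −30 °C) is added to the enol ether to give the dibromocyclopropane F1. On warming, F1 should open by cyclopropyl–allyl cation ring opening, with loss of bromotrimethylsilane, to the ring-enlarged 2-bromo enone F2. Radical hydrodebromination (Bu3SnH, AIBN, benzene, 80 °C) comes back to the route at 7.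

Step 7. What may go wrong: β-elimination of the silyloxy group from the C7 lithium enolate, or competing deprotonation at C9. Fallback: it sets out from 9 and uses a Stork enamine alkylation, so that no strongly basic enolate is formed. Condensation with pyrrolidine (TsOH cat., benzene, reflux with removal of water) should give the less substituted pyrrolidine enamine F3. Alkylation with methyl bromoacetate in MeCN gives the iminium bromide F4, and hydrolysis with aqueous NaOAc/AcOH comes back to the route at 10.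

Step 11. What may go wrong: E2 elimination of the activated axial alcohol toward C7 or C9, esterification with retention through an acyloxyphosphonium path, or phosphine addition to the methylene lactone. Fallback: it sets out from 12 and sets the C8 configuration at the reduction instead of by inversion. SmI2 (THF, i-PrOH) should reduce the ketone under electron-transfer, product-stability control to the equatorial 8α-alcohol F5. Methylenation as in step 10 passes through the Mannich base F6 and its methiodide F7 to the 8α-hydroxy methylene lactone F8. Yamaguchi esterification with 17 (2,4,6-trichlorobenzoyl chloride, Et3N, then DMAP, toluene) proceeds with retention and comes back to the route at 18.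

Further compounds
F1 | step 5 | tert-butyl{[6,6-dibromo-1-methyl-2-(prop-1-en-2-yl)-5-[(trimethylsilyl)oxy]bicyclo[3.1.0]hexan-3-yl]oxy}dimethylsilane (configuration as in 5) | C[C@@]12C(Br)(Br)[C@]1(O[Si](C)(C)C)C[C@H](O[Si](C)(C)C(C)(C)C)[C@H]2C(C)=C
F2 | step 5 | (4S,5S)-2-bromo-5-[(tert-butyldimethylsilyl)oxy]-3-methyl-4-(prop-1-en-2-yl)cyclohex-2-en-1-one | CC1=C(Br)C(=O)C[C@H](O[Si](C)(C)C(C)(C)C)[C@H]1C(C)=C
F3 | step 7 | pyrrolidine enamine (C7=C8) of ketone 9 | C=C[C@]1(C)CC(N2CCCC2)=C[C@H](O[Si](C)(C)C(C)(C)C)[C@H]1C(C)=C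
F4 | step 7 | C7-alkylated pyrrolidinium (iminium) bromide of 10 (C7 epimers) | C=C[C@]1(C)CC(=[N+]2CCCC2)C(CC(=O)OC)[C@H](O[Si](C)(C)C(C)(C)C)[C@H]1C(C)=C.[Br-]
F5 | step 11 | (3aR,4S,6S,7S,7aR)-6-ethenyl-4-hydroxy-6-methyl-7-(prop-1-en-2-yl)hexahydro-1-benzofuran-2(3H)-one | C=C[C@]1(C)C[C@H](O)[C@H]2CC(=O)O[C@@H]2[C@H]1C(C)=C
F6 | step 11 | 3-[(dimethylamino)methyl] derivative of F5 (C3 epimers) | C=C[C@]1(C)C[C@H](O)[C@H]2C(CN(C)C)C(=O)O[C@@H]2[C@H]1C(C)=C
F7 | step 11 | trimethylammonium iodide (methiodide) of F6 | C=C[C@]1(C)C[C@H](O)[C@H]2C(C[N+](C)(C)C)C(=O)O[C@@H]2[C@H]1C(C)=C.[I-]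
F8 | step 11 | (3aR,4S,6S,7S,7aR)-6-ethenyl-4-hydroxy-6-methyl-3-methylidene-7-(prop-1-en-2-yl)hexahydro-1-benzofuran-2(3H)-one | C=C[C@]1(C)C[C@H](O)[C@H]2C(=C)C(=O)O[C@@H]2[C@H]1C(C)=C
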